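**Remark on the chemistry (assumption):** the configuration string of the target corresponds to (2S,3R), which for this constitutionally symmetric chain is the achiral meso form, so only relative configuration has to be controlled. The key-step structures were checked atom by atom (Z alkene; C–S–C dipole C16H16O2S; cycloadduct C36H36O8S with cis aroyl groups) and are mutually consistent as drawn. Steps 1 and 3 each join two molecules of one starting material to a central unit, and step 4 uses chlorotrimethylsilane twice; the second molar equivalent is entered in each case as a reagent that adds atoms, so that every atom of the product is accounted for.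

## Structural features

The target is an open butane-1,4-dione chain in which the carbonyl carbons C1 and C4 each carry a 2,4-dihydroxyphenyl ring (rings A) and C2 and C3 each carry a 4-hydroxybenzyl group through the methylene carbons C2' and C3' (rings B); formally it is a dihydrochalcone joined to itself α to α. C2 and C3 are directly bonded stereocentres with identical substituent sets and opposite descriptors, so the molecule is meso and only their relative configuration matters. Both stand α to an aryl ketone and can epimerise through the enol or enolate to the racemic diastereomer. The 1,4-diketone can lose water to a furan under acid, and a free ortho phenol of ring A would add to any enone placed next to its ketone. The real difficulty is the C2/C3 relative configuration in a flexible, symmetric, enolisable chain, over which simple enolate dimerisation gives no control. The feature exploited is the four-carbon path C2'–C2–C3–C3': one sulfur atom between C2' and C3' turns it into a thiolane in which C2 and C3 are ring carbons 3 and 4, and cis aroyl groups on that ring are exactly the meso relation. That thiolane is the [3+2] adduct of the C2=C3 bond of a Z-1,2-diaroylethylene and a C–S–C dipole carrying both rings B.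

## Logic of the disconnections

**13 from 12.** Going backwards, all six phenols are capped as methyl ethers; forwards, six O–CH3 bonds are cleaved last. Free phenols would protonate the ylide and the organolithium reagent, and a free ortho phenol would cyclise onto the enedione. One protecting group for all six oxygens keeps the end to one operation. The forward step must remove six methyl groups with a Lewis acid without enolising C2/C3 or dehydrating the 1,4-diketone.

**12 from 11.** Two benzylic C–H bonds at C2' and C3' are replaced, in the backward sense, by two C–S bonds to one sulfur atom. This turns an acyclic relative-configuration problem into a cis/trans problem on a five-membered ring and makes the four skeletal carbons a cycloaddition product. The forward step must hydrogenolyse both benzylic C–S bonds and leave two aryl ketones and their α-centres untouched.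

**11 from 10 and 4.** The bonds C2–C2' and C3–C3' are cut together, the retro-[3+2] opening of the thiolane. This is the one pair of bonds whose formation can be stereospecific, because the alkene geometry of 4 is translated directly into the C2/C3 relation. The skeleton splits into two symmetrical halves, each from one aromatic building block. The addition must be suprafacial and concerted, and 4 must keep its Z geometry until it has reacted.

**10 from 8 through 9.** The dipole cannot be stored, so it is traced to a sulfoxide whose two C–Si bonds and S–O bond break in the flask as hexamethyldisiloxane departs. Silicon on both benzylic carbons makes the elimination symmetric and base-free. The oxidant must stop at the sulfoxide, leave no acid behind and act below the temperature of the silyl shift.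

**8 from 6 through 7.** The two C–Si bonds are cut, leading to the plain dibenzylic sulfide. This uses the acidity of the benzylic C–H bonds next to sulfur. The forward step must silylate once on each side and not twice on one carbon.

**6 from 5.** The two C–S bonds are cut to two molecules of 5 and sulfide ion, with no selectivity issue; the forward step needs only the correct two-to-one stoichiometry.

**4 from 3.** No bond is cut; the Z alkene is traced to its E isomer, the only one directly available by acylation. The forward isomerisation runs uphill, hence light.

**3 from 1 and 2.** The two aryl–carbonyl bonds are cut, giving 1 twice and 2 once. The ring substituents direct acylation to the required position, so both rings A and the enedione arise in one operation. The ortho methyl ethers must survive AlCl3.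

## Other disconnections considered

Alternative 1: The cut takes both rings B apart. Each para-oxygenated benzene ring is divided into a terminal alkyne and a 2-oxygenated butadiene (four C–C bonds in all), and the stereocentres are carried by dimethyl meso-2,3-di(prop-2-yn-1-yl)succinate A2.
- Forward step: CoBr2(dppe), reduced by Zn and activated by ZnI2, would couple each alkyne of A2 with 2-(trimethylsilyloxy)buta-1,3-diene A3 through a cobaltacycle to a 1,4-cyclohexadiene with the para pattern. DDQ would dehydrogenate both rings, and loss of the silyl groups on work-up would give dimethyl meso-2,3-bis(4-hydroxybenzyl)succinate A1.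
- In favour: A2 descends from cis-cyclohex-4-ene-1,2-dicarboxylic anhydride A4 by ring cleavage and alkynylation, so the meso relation is locked by a ring fusion from the start. On this point it is the better plan, since that is a sturdier source of relative configuration than the light-generated Z alkene of 4. The α-ester centres are also less prone to enolise than α-keto centres, and no sulfur or nickel is needed.
- Against: the key step builds the easy part (two phenol rings) and sets no stereocentre, while rings A and both ketones are still missing. Turning two ester carbons that flank adjacent stereocentres into 2,4-dioxygenated aryl ketones means either Friedel–Crafts acylation, where a 3-arylpropanoyl electrophile can close onto its own ring B, or aryl-metal addition, whose basicity threatens C2/C3. The phenols of A1 would need protection first, and the 1,7-diyne of A2 invites cobalt-mediated alkyne trimerisation.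
- Step economy: about four steps to A2, the coupling/aromatisation, and four or more to install rings A and deprotect, against seven in all for the chosen route.

Alternative 2: The cut is at the two CH2–aryl bonds of rings B, leading to purchased meso-2,3-dimethylsuccinic acid A6 as its bis(quinolin-8-yl)amide A7.
- Forward step: Pd(OAc)2 with AgOAc would arylate one C–H bond of each methyl group of A7 with 4-iodoanisole A8 to give meso-2,3-bis(4-methoxybenzyl)-N1,N4-di(quinolin-8-yl)succinamide A5. The amide and quinoline nitrogens chelate divalent palladium, a methyl C–H bond breaks by concerted metalation–deprotonation in a five-membered palladacycle, A8 adds oxidatively to give tetravalent palladium, and reductive elimination forms the C–C bond while AgOAc removes iodide.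
- In favour: the meso configuration is bought, no alkene geometry has to be preserved, and the reaction type is well established for methyl groups β to such amides. On origin of stereochemistry and on the number of steps to the key intermediate (two) it is the equal or the better of the chosen plan.
- Against: two bidentate amides on neighbouring carbons can tie up palladium or close to a cyclic imide on heating. Each methyl group may be arylated twice, and the methine C–H of the neighbouring carbon is also β to an amide. Rings A remain absent, and two robust secondary amides must be cleaved and converted into aryl ketones next to the stereocentres, with the same cyclisation and epimerisation hazards as in Alternative 1.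
- Step economy: amide formation, arylation, auxiliary removal, ketone construction and demethylation come to about eight or nine steps. That is roughly level with the chosen seven, but the hardest steps fall after the stereocentres exist.

Alternative 3: The cut is at the two C–O bonds ortho to the ketones on rings A, leading to meso-1,4-bis(4-methoxyphenyl)-2,3-bis(4-methoxybenzyl)butane-1,4-dione A10.
- Forward step: [Ir(OMe)(cod)]2 with AsPh3 and B2pin2 would borylate the C–H bond ortho to each ketone. The weakly bound arsine leaves a site on the iridium tris(boryl) for the carbonyl oxygen, which steers C–H oxidative addition to the ortho position. NaBO3 would then oxidise both C–B bonds in the same pot to give meso-1,4-bis(2-hydroxy-4-methoxyphenyl)-2,3-bis(4-methoxybenzyl)butane-1,4-dione A9.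
- In favour: the ortho oxygen, the source of the AlCl3-demethylation and oxa-Michael concerns in steps 1 and 2 of the chosen route, would arrive late and already free, and the enedione chemistry could be run in the simpler 4-methoxyphenyl series. On those points it is the better plan. The final demethylation is equal (four ethers instead of six).
- Against: it does not touch the real difficulty. A10 must still be made with the C2/C3 relation in place, most simply by the cycloaddition–desulfurisation sequence of the chosen plan, so it is an addition to the thiolane strategy and not a replacement. The borylation would expose an enolisable 1,4-diketone to a boron reagent at elevated temperature and then to basic perborate, inviting epimerisation, carbonyl reduction or boron enolate formation. The second ortho position of each ring A could be borylated as well.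
- Step economy: one step more than the chosen route for no gain in stereocontrol.

Key step: step 5

## Route

Step 1
Reactants: 1 1,3-dimethoxybenzene (2.05 equiv in all); 2 fumaryl chloride (1.0 equiv)
Product: 3 (E)-1,4-bis(2,4-dimethoxyphenyl)but-2-ene-1,4-dione
Conditions: AlCl3 (2.3 equiv), CH2Cl2, −10 → 0 °C; ice/aq HCl
Reagents that add atoms: 1,3-dimethoxybenzene (second molar equivalent of 1), COc1cccc(OC)c1
Why: Double Friedel–Crafts acylation in which each of the two acyl chloride–AlCl3 termini of 2 attacks C4 of one molecule of 1 (para to one methoxy, ortho to the other), so two molecules of 1 are consumed per molecule of 2 and two molecules of HCl are released. The first ketone deactivates its ring against a second acylation and the E geometry of 2 is carried through; low temperature limits AlCl3 cleavage of the ortho methyl ether and conjugate addition of the arene to the product.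

Step 2
Reactants: 3 (E)-1,4-bis(2,4-dimethoxyphenyl)but-2-ene-1,4-dione
Product: 4 (Z)-1,4-bis(2,4-dimethoxyphenyl)but-2-ene-1,4-dione
Conditions: hν (420 nm LED), degassed CH2Cl2, 20 °C; crystallise in the dark
Reagents that add atoms: none
Why: Photochemical E to Z isomerisation of a 1,2-diaroylethylene: the planar, coloured E isomer absorbs the visible light and the twisted, nearly colourless Z isomer does not, so the photostationary state should lie far on the Z side; an aprotic solvent and long-wavelength light avoid the ultraviolet rearrangements of cis-diaroylethylenes.

Step 3
Reactants: 5 4-methoxybenzyl chloride (2.0 equiv in all)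
Product: 6 bis(4-methoxybenzyl) sulfide
Conditions: Na2S·9H2O (1.0 equiv per 2.0 equiv of 5), DMF, 20 °C
Reagents that add atoms: sodium sulfide (used as Na2S·9H2O), [Na+].[Na+].[S-2]; 4-methoxybenzyl chloride (second molar equivalent of 5), COc1ccc(CCl)cc1
Why: Two successive SN2 displacements of benzylic chloride, the first by sulfide on one molecule of 5 and the second by the resulting thiolate on a second molecule of 5, give the symmetrical thioether and two equivalents of sodium chloride; DMF avoids solvolysis of the reactive chloride.

Step 4
Reactants: 6 bis(4-methoxybenzyl) sulfide
Product: 8 bis[(4-methoxyphenyl)(trimethylsilyl)methyl] sulfide (meso/racemic mixture), via monosilyl sulfide 7 (not isolated)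
Conditions: s-BuLi (1.05 equiv), TMEDA, THF, −78 °C; TMSCl (1.1 equiv); then s-BuLi (1.05 equiv), TMEDA, −78 °C; TMSCl (1.1 equiv), −78 → 0 °C
Reagents that add atoms: chlorotrimethylsilane (first charge), C[Si](C)(C)Cl; chlorotrimethylsilane (second charge), C[Si](C)(C)Cl
Why: α-Lithiation of a benzyl sulfide (carbanion stabilised by sulfur and the aryl ring) followed by C-silylation, run twice in one flask; in 7 the unhindered benzylic CH2 should be deprotonated in preference to the crowded silylated carbon, and −78 °C suppresses the 1,2-shift of the lithiated sulfide. The diastereomer mixture of 8 is immaterial because both silicon-bearing carbons become sp2 in the ylide.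

Step 5
Reactants: 8 bis[(4-methoxyphenyl)(trimethylsilyl)methyl] sulfide; 4 (Z)-1,4-bis(2,4-dimethoxyphenyl)but-2-ene-1,4-dione
Product: 11 3,4-cis-bis(2,4-dimethoxybenzoyl)-2,5-cis-bis(4-methoxyphenyl)thiolane (each aryl group trans to its neighbouring aroyl group; meso), via disilyl sulfoxide 9 (not isolated), via 1,3-bis(4-methoxyphenyl)thiocarbonyl ylide 10 (not isolated)
Conditions: 8, DMDO (1.0 equiv, acetone), CH2Cl2, −78 °C; then 4, MeCN, −78 → 40 °C, dark
Reagents that add atoms: none
Why: Oxygen transfer to sulfur gives 9, which on warming undergoes the sila-Pummerer sequence: one silyl group shifts from carbon to the sulfoxide oxygen, silanolate leaves to give a thionium ion, and the silanolate removes the second silyl group as hexamethyldisiloxane, unveiling 10. The ylide is a four-electron C–S–C dipole whose HOMO matches the low LUMO of the doubly acylated alkene of 4, and it adds to both alkene carbons on the same face in one concerted suprafacial [3+2] step. The closest known reaction type is the Huisgen-type 1,3-dipolar cycloaddition of thiocarbonyl ylides, released by 1,3-elimination from α-silyl sulfoxides, to maleates, fumarates and enones with retention of alkene geometry. The thiolane closes by cycloaddition: the target bonds C2–C2' and C3–C3' (thiolane bonds C2–C3 and C4–C5) form in the same event, so no exo or endo chain cyclisation is involved. Ring carbons C3 and C4 inherit their cis relation from the Z geometry of 4, which is the meso relation of the target. Ring carbons C2 and C5 are set by the ylide geometry (both aryl groups outward gives 2,5-cis) and by approach with the aryl groups away from the aroyl groups, but their configuration is irrelevant because both become CH2. The step needs retention of the Z geometry, addition to C=C and not to C=O, and trapping faster than closure of 10 to a thiirane; the two aroyl groups make the alkene the best acceptor present, and the neutral, aprotic, dark conditions with an acid-free oxidant offer no catalyst for Z to E isomerisation or for epimerisation of the α-keto ring carbons, while the ylide is released slowly in the presence of its trap.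

Step 6
Reactants: 11 3,4-cis-bis(2,4-dimethoxybenzoyl)-2,5-cis-bis(4-methoxyphenyl)thiolane
Product: 12 meso-1,4-bis(2,4-dimethoxyphenyl)-2,3-bis(4-methoxybenzyl)butane-1,4-dione
Conditions: Raney Ni (W-2, washed neutral, deactivated in refluxing acetone), acetone/THF, 20 → 45 °C
Reagents that add atoms: none
Why: Nickel desulfurisation (hydrogenolysis of both benzylic C–S bonds by hydrogen-laden Raney Ni) turns ring carbons 2 and 5 into the two benzylic CH2 groups; C3 and C4 are not touched, so their cis relation becomes the meso configuration of the chain. Neutral, acetone-deactivated nickel is chosen so that the electron-rich aryl ketones are not reduced and the α-centres are not epimerised by residual alkali.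

Step 7
Reactants: 12 meso-1,4-bis(2,4-dimethoxyphenyl)-2,3-bis(4-methoxybenzyl)butane-1,4-dione
Product: 13 meso-(2S,3R)-1,4-bis(2,4-dihydroxyphenyl)-2,3-bis(4-hydroxybenzyl)butane-1,4-dione (CNP0406969.1)
Conditions: BBr3 (12 equiv), CH2Cl2, −78 → 10 °C; ice-water
Reagents that add atoms: none
Why: BBr3 cleavage of aryl methyl ethers: each ether oxygen binds boron and bromide removes the methyl group as bromomethane; the two ortho ethers go first, forming six-membered boron chelates that tie up the ketone carbonyls and should hold back enolisation and furan formation while the other four ethers are cleaved. Hydrolysis frees the six phenols without touching C2 and C3.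

## Compound list

1 | 1,3-dimethoxybenzene | COc1cccc(OC)c1 | starting material
2 | fumaryl chloride ((E)-but-2-enedioyl dichloride) | O=C(Cl)/C=C/C(=O)Cl | starting material
3 | (E)-1,4-bis(2,4-dimethoxyphenyl)but-2-ene-1,4-dione | COc1ccc(C(=O)/C=C/C(=O)c2ccc(OC)cc2OC)c(OC)c1 | intermediate
4 | (Z)-1,4-bis(2,4-dimethoxyphenyl)but-2-ene-1,4-dione | COc1ccc(C(=O)/C=C\C(=O)c2ccc(OC)cc2OC)c(OC)c1 | intermediate
5 | 4-methoxybenzyl chloride | COc1ccc(CCl)cc1 | starting material
6 | bis(4-methoxybenzyl) sulfide | COc1ccc(CSCc2ccc(OC)cc2)cc1 | intermediate
7 | 4-methoxybenzyl (4-methoxyphenyl)(trimethylsilyl)methyl sulfide (racemic) | COc1ccc(CSC(c2ccc(OC)cc2)[Si](C)(C)C)cc1 | intermediate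
8 | bis[(4-methoxyphenyl)(trimethylsilyl)methyl] sulfide (meso/racemic mixture) | COc1ccc(C(SC(c2ccc(OC)cc2)[Si](C)(C)C)[Si](C)(C)C)cc1 | intermediate
9 | bis[(4-methoxyphenyl)(trimethylsilyl)methyl] sulfoxide (diastereomer mixture) | COc1ccc(C([Si](C)(C)C)S(=O)C(c2ccc(OC)cc2)[Si](C)(C)C)cc1 | intermediate
10 | 1,3-bis(4-methoxyphenyl)thiocarbonyl ylide | COc1ccc(/C=[S+]/[CH-]c2ccc(OC)cc2)cc1 | intermediate
11 | 3,4-cis-bis(2,4-dimethoxybenzoyl)-2,5-cis-bis(4-methoxyphenyl)thiolane (aryl trans to neighbouring aroyl; meso; epimers at C2/C5 equally usable) | O=C(c1ccc(OC)cc1OC)[C@@H]1[C@@H](c2ccc(OC)cc2)S[C@@H](c2ccc(OC)cc2)[C@@H]1C(=O)c1ccc(OC)cc1OC | intermediate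
12 | meso-1,4-bis(2,4-dimethoxyphenyl)-2,3-bis(4-methoxybenzyl)butane-1,4-dione | O=C(c1ccc(OC)cc1OC)[C@@H](Cc1ccc(OC)cc1)[C@@H](Cc1ccc(OC)cc1)C(=O)c1ccc(OC)cc1OC | intermediate
13 | meso-(2S,3R)-1,4-bis(2,4-dihydroxyphenyl)-2,3-bis(4-hydroxybenzyl)butane-1,4-dione | O=C(c1ccc(O)cc1O)[C@@H](Cc1ccc(O)cc1)[C@@H](Cc1ccc(O)cc1)C(=O)c1ccc(O)cc1O | target

## Step count and least certain steps

Total: 7 steps. Longest linear sequence: 5 steps (steps 3, 4, 5, 6, 7 from 5; the branch of steps 1 and 2 joins at step 5).

**Step 5 (key step).** The most likely failure is loss of stereospecificity. Either 4 isomerises from Z to E before it is trapped, or the addition goes in two stages through a thionium/enolate zwitterion that the 4-methoxyphenyl groups could stabilise; both would erode the cis relation. A second danger is closure of the ylide to a thiirane faster than the twisted Z alkene traps it. The fallback abandons the sulfur template and sets out from 1. Friedel–Crafts acylation of 1 with 3-(4-methoxyphenyl)propanoyl chloride (COc1ccc(CCC(=O)Cl)cc1; AlCl3, CH2Cl2, 0 °C) gives 1-(2,4-dimethoxyphenyl)-3-(4-methoxyphenyl)propan-1-one F1. Oxidative dimerisation of its lithium enolate (LiN(i-Pr)2, THF, −78 °C; CuCl2, DMF, −78 → 20 °C) forms the C2–C3 bond directly and should give 12 together with rac-(2R,3R)-1,4-bis(2,4-dimethoxyphenyl)-2,3-bis(4-methoxybenzyl)butane-1,4-dione F2, from which 12 would be separated by crystallisation or chromatography. The route is rejoined at 12. This gives up stereocontrol in exchange for a certain bond formation.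

**Step 2.** The most likely failure is over-irradiation chemistry in place of clean isomerisation: photorearrangement of the cis-diaroylethylene, or hydrogen abstraction from the ortho methoxy group by the excited ketone, both of which consume the Z isomer as it forms. The fallback sets out from 3. Reductive cyclisation (SnCl2·2H2O, HCl, AcOH, 80 °C) gives 2,5-bis(2,4-dimethoxyphenyl)furan F3. Oxidative ring opening (mCPBA, NaHCO3, CH2Cl2, 0 °C) unveils the enedione with the Z geometry dictated by the ring. The route is rejoined at 4.

**Step 4.** The most likely failure is wrong regiochemistry in the second metalation: silicon acidifies the already silylated carbon, so geminal disilylation may compete. Rearrangement of the lithiated sulfide on warming is a second risk. The fallback sets out from 5 and installs silicon before sulfur. Barbier silylation (Mg, TMSCl, THF) gives (4-methoxybenzyl)trimethylsilane F4. α-Lithiation of F4 (s-BuLi, TMEDA, THF, −78 °C) and reaction of two equivalents of the anion with bis(phenylsulfonyl) sulfide (O=S(=O)(SS(=O)(=O)c1ccccc1)c1ccccc1) forms both C–S bonds with each silyl group already in place. The route is rejoined at 8.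

**Step 6.** The most likely failure is poor chemoselectivity of the nickel: reduction of one or both aryl ketones, or base-induced epimerisation or β-elimination of sulfur if the nickel is not neutral. The fallback sets out from 11 and accepts over-reduction. Ni2B (from NiCl2·6H2O and NaBH4, MeOH/THF, 0 °C) should cleave both C–S bonds and reduce both ketones to give 1,4-bis(2,4-dimethoxyphenyl)-2,3-bis(4-methoxybenzyl)butane-1,4-diol F5 (meso backbone, carbinol centres as a mixture). Dess–Martin periodinane (NaHCO3, CH2Cl2, 20 °C) would reoxidise it under buffered, non-basic conditions. The route is rejoined at 12.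

**Step 7.** The most likely failure is acid-driven damage to the open 1,4-diketone during the long exposure needed for six ethers: cyclodehydration to a furan, or enolisation that scrambles C2/C3. The fallback sets out from 11 and reverses the last two operations. BBr3 (CH2Cl2, −78 → 10 °C) applied to the thiolane, where furan formation would need a strained ring-fused product, gives 3,4-cis-bis(2,4-dihydroxybenzoyl)-2,5-cis-bis(4-hydroxyphenyl)thiolane F6. Raney Ni desulfurisation of F6 (neutral, acetone/THF) then gives the target. The route is rejoined at 13.

## Further compounds

F1 | step 5 | 1-(2,4-dimethoxyphenyl)-3-(4-methoxyphenyl)propan-1-one | COc1ccc(CCC(=O)c2ccc(OC)cc2OC)cc1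
F2 | step 5 | rac-(2R,3R)-1,4-bis(2,4-dimethoxyphenyl)-2,3-bis(4-methoxybenzyl)butane-1,4-dione (the 2R,3R enantiomer drawn) | O=C(c1ccc(OC)cc1OC)[C@H](Cc1ccc(OC)cc1)[C@@H](Cc1ccc(OC)cc1)C(=O)c1ccc(OC)cc1OC
F3 | step 2 | 2,5-bis(2,4-dimethoxyphenyl)furan | COc1ccc(-c2ccc(-c3ccc(OC)cc3OC)o2)c(OC)c1
F4 | step 4 | (4-methoxybenzyl)trimethylsilane | COc1ccc(C[Si](C)(C)C)cc1
F5 | step 6 | 1,4-bis(2,4-dimethoxyphenyl)-2,3-bis(4-methoxybenzyl)butane-1,4-diol (meso backbone, carbinol centres undefined) | OC(c1ccc(OC)cc1OC)[C@@H](Cc1ccc(OC)cc1)[C@@H](Cc1ccc(OC)cc1)C(O)c1ccc(OC)cc1OC
F6 | step 7 | 3,4-cis-bis(2,4-dihydroxybenzoyl)-2,5-cis-bis(4-hydroxyphenyl)thiolane | O=C(c1ccc(O)cc1O)[C@@H]1[C@@H](c2ccc(O)cc2)S[C@@H](c2ccc(O)cc2)[C@@H]1C(=O)c1ccc(O)cc1O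
A1 | alternative 1 | dimethyl meso-2,3-bis(4-hydroxybenzyl)succinate | COC(=O)[C@@H](Cc1ccc(O)cc1)[C@@H](Cc1ccc(O)cc1)C(=O)OC
A2 | alternative 1 | dimethyl meso-2,3-di(prop-2-yn-1-yl)succinate | COC(=O)[C@@H](CC#C)[C@@H](CC#C)C(=O)OC
A3 | alternative 1 | 2-(trimethylsilyloxy)buta-1,3-diene | C=CC(=C)O[Si](C)(C)C
A4 | alternative 1 | cis-cyclohex-4-ene-1,2-dicarboxylic anhydride | O=C1OC(=O)[C@@H]2CC=CC[C@H]12
A5 | alternative 2 | meso-2,3-bis(4-methoxybenzyl)-N1,N4-di(quinolin-8-yl)succinamide | O=C(Nc1cccc2cccnc12)[C@@H](Cc1ccc(OC)cc1)[C@@H](Cc1ccc(OC)cc1)C(=O)Nc1cccc2cccnc12
A6 | alternative 2 | meso-2,3-dimethylsuccinic acid | O=C(O)[C@@H](C)[C@@H](C)C(=O)O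
A7 | alternative 2 | meso-2,3-dimethyl-N1,N4-di(quinolin-8-yl)succinamide | O=C(Nc1cccc2cccnc12)[C@@H](C)[C@@H](C)C(=O)Nc1cccc2cccnc12
A8 | alternative 2 | 4-iodoanisole | COc1ccc(I)cc1
A9 | alternative 3 | meso-1,4-bis(2-hydroxy-4-methoxyphenyl)-2,3-bis(4-methoxybenzyl)butane-1,4-dione | O=C(c1ccc(OC)cc1O)[C@@H](Cc1ccc(OC)cc1)[C@@H](Cc1ccc(OC)cc1)C(=O)c1ccc(OC)cc1O
A10 | alternative 3 | meso-1,4-bis(4-methoxyphenyl)-2,3-bis(4-methoxybenzyl)butane-1,4-dione | O=C(c1ccc(OC)cc1)[C@@H](Cc1ccc(OC)cc1)[C@@H](Cc1ccc(OC)cc1)C(=O)c1ccc(OC)cc1
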